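(The runs are calculated from invented constants; scatter was added.)

The birch run at 75 °C showed one steady number. X gained per J lost, s (the integral selectivity), read 0.552 at 4.00 min and 0.554 at 25.0 min, against 0.189 at the end of cedar. That steadiness shows no loss of X, but a reading carries a scatter of 0.5 percentage points, so I asked how much loss birch could hide. If X forms about evenly, its mean age is half the run, and a first-order loss with constant k removes a fraction k·t/2 of it. Setting that removal equal to two standard deviations of the last X reading gives k_h = 0.159 h⁻¹, the hidden-loss constant: the largest first-order loss of X that birch conceals at that level.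

| flask | J | temperature | remark | time |
|---|---|---|---|---|
| cedar | 2.5 M | 48 °C | run made earlier |  |
| birch | 2.5 M | 75 °C | run made earlier |  |
| amber | 1.8 M | 35 °C |  | 2.5 h |
| teal | 1.8 M | 85 °C |  | 2.5 h |
| grey | 1.8 M | 60 °C |  | 2.5 h |

- cedar (time / min: X / %, J / %): 5.00: 0.3, 98.5; 15.0: 1.4, 95.1; 25.0: 1.9, 92.4; 40.0: 2.0, 88.0; 60.0: 2.5, 83.6; 80.0: 4.0, 79.9; 90.0: 4.3, 77.2
- birch (time / min: X / %, J / %): 1.33: 1.9, 95.4; 4.00: 7.4, 86.6; 6.00: 10.0, 80.6; 12.0: 18.3, 66.9; 15.0: 20.9, 60.8; 20.0: 25.2, 53.0; 25.0: 30.1, 45.7

(scatter of a reading: 0.5 percentage points)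

* the flask that comes out highest in amount of X, in percent of the J charged, or "all alike" when all lie within 1.5 percentage points (amber / teal / grey / all alike)
* X at the end, in percent of the J charged, amber
* X at the end, in percent of the J charged, teal
* X at the end, in percent of the J charged, grey



I bracketed X in teal. From above, I carried the rise of s from cedar to birch on in a straight line to 85 °C, which gives 0.690. With the whole charge lost and X kept, that straight line gives an upper estimate of 69.0%; it is an estimate and no hard limit, since the charge itself allows 100%. From below, I took birch's s with the whole charge lost; the forecast puts the loss at 97%. I let k_h run twice as fast in the hotter teal and act over the full 2.5 h, which gives 25.0%. The readings do not separate zero loss from k_h, so my bracket stayed that wide.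

The forecast named teal highest, with amber 0.9%, grey 21% and teal 64% (52% to 72%), “assuming X survives”. Its teal value lay inside my bracket, above the middle, and its high end lay above my upper estimate.

Teal came out highest, teal, at 32.4%, with grey 26.2% and amber 1.23%.

    J → X (k = 0.170 h⁻¹, Ea = 119 kJ mol⁻¹)
    2 J → G (k = 0.0790 M⁻¹ h⁻¹, Ea = 69.0 kJ mol⁻¹)
    X → E (k = 0.00190 h⁻¹, Ea = 114 kJ mol⁻¹)
    X → L (k = 0.0280 h⁻¹, Ea = 104 kJ mol⁻¹)
    (constants at 60 °C)

Teal's 32.4% lies inside the bracket, 32 points under the forecast. In teal, X stood at 53.5% at 1.25 h and 32.4% at 2.50 h, while L rose from 25.2% to 45.5%. Between those times the first-order constant of X in teal is 0.403 h⁻¹, 2.53 times k_h. Grey held X at 41.9% at 10.0 h and 31.7% at 25.0 h, a net constant of 0.0186 h⁻¹, below the 0.159 h⁻¹ of birch.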